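Green cannot be sending every bit of its lost J into Z: by 15.0 h J is down 37.6 % of its charge, yet Z stands at 12.3 %.

| setting | green | south | north-west | west |
|---|---|---|---|---|
| J | 1.2 M | 0.80 M | 1.5 M | 3.0 M |
| E | 0.486 M | 0.486 M | 0.486 M | 0.486 M |
| remark | run made earlier |  |  |  |
| time |  | 15 h | 15 h | 15 h |

green run (percent of the J charged)

| time / h | Z / % | J / % |
|---|---|---|
| 1.33 | 3.7 | 93.7 |
| 4.00 | 7.9 | 84.4 |
| 8.00 | 10.4 | 74.0 |
| 10.0 | 11.7 | 69.7 |
| 15.0 | 12.3 | 62.4 |

(standard deviation of a reading: 0.5 percentage points)

- [Z] at the end for south, north-west, west, in this order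
- how the row runs (hardly changes / falls, then rises / falls all the way / rises all the way / rises, then falls)

- what was read earlier has a scatter of 0.5 percentage points, one standard deviation
- "hardly changes" means that all values lie within two and a half points (for a concentration: within two and a half percent of the largest)

For the quick number you asked for: green's Z gained 0.6 percentage points between 10.0 h and 15.0 h, so it stalled near a read 0.148 M. The first green reading gives 0.0572 L mol⁻¹ h⁻¹ as the make coefficient, Z formed per hour per unit of J times E at the charge; that reading carries 0.5 points on 3.7 %. With J frozen at its charge, E decays pseudo-first-order: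

half-life of E = ln(2) / (make coefficient × J charged)

green 10.1 h
south 15.1 h
north-west 8.07 h
west 4.04 h

Green's half-life sits where its Z stalled. The starting rate times this half-life is ln(2) × E charged, 0.337 M, for any J at this make coefficient and E charge, so in the frozen picture J moves the time of the stall and leaves its height. The reckoning here therefore puts all 3 flasks near 0.148 M. South reaches its half-life about at 15 h, and west is 3.71 half-lives along by then; this frozen picture holds no loss of Z, so the row it gives hardly changes.

Your forecast differs: 0.105 M, 0.175 M, 0.265 M, rises all the way, on the ground that “Z is near equilibrium with the remaining J”.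

The flasks give 0.127 M, 0.150 M, 0.139 M: rises, then falls, turning at J 1.8 M.

    J + E ⇌ Z + G (K = 0.210, k = 8.90 × 10⁻⁴ L mol⁻¹ min⁻¹)
    J + Z → L (k = 6.60 × 10⁻⁴ L mol⁻¹ min⁻¹)
    2 J → Q (k = 1.30 × 10⁻⁴ L mol⁻¹ min⁻¹)

South's half-life of 15.1 h is longer than 7.50 h, and its Z climbed from 12.4 % to 15.9 % of the J charged by 15.0 h. West's half-life of 4.04 h is shorter, and its Z fell from 5.75 % to 4.63 %.

(Readings and results come from a simulation from invented constants.)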